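The carbocycle is closed by the aldol half of a catalytic asymmetric Robinson annulation, and the pyridine is condensed onto the resulting enone last. The route has not been run; the sense of induction in step 6 is to be assigned by a test reaction.

**Strategy.** In tetrahydroquinoline numbering, the pyridine is read as ammonia condensed onto a latent C8a ketone and a latent C2 aldehyde. Ring-fusion carbon C4a then becomes a ketone α-carbon, and C5, the CH2 beside quaternary C6, an aldehyde carbon. The carbocycle is therefore closed through the C4a–C5 bond by the aldol condensation that ends the annulation. In one operation a racemic, configurationally labile 2-aryl-4-(formamido)butanal and an acetal-bearing vinyl ketone should give the (R)-4,4-disubstituted cyclohexenone, setting C6 stereoconvergently. The C4a=C5 enone bond stores the oxidation level of the pyridine, so ammonium acetate should then aromatise directly.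

Key step: step 6

Assumption: the enantiomer of the amine–thiourea catalyst in step 6 is taken to be the one that favours the (R)-enone.

**Step 1**
Reactants: 1 2-chloro-N-methylethanamine hydrochloride
Product: 2 N-(2-chloroethyl)-N-methylformamide
Conditions: N-formylsaccharin (1.1 equiv), Et3N (2.2 equiv), THF, 0 °C → rt
Reagents that add atoms: N-formylsaccharin O=CN1C(=O)c2ccccc2S1(=O)=O
Why: N-formylation by acyl transfer from an activated N-formyl imide is fast at 0 °C and should cap the secondary amine as soon as it is freed from its salt, before it can close to an aziridinium ion.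

**Step 2**
Reactants: 2 N-(2-chloroethyl)-N-methylformamide; 3 (3,4-dimethoxyphenyl)acetonitrile
Product: 4 2-(3,4-dimethoxyphenyl)-4-[formyl(methyl)amino]butanenitrile (racemic)
Conditions: NaH (1.0 equiv), NaI (10 mol%), THF/DMF (4:1), 0 → 45 °C; 3 in slight excess
Reagents that add atoms: none
Why: SN2 C-alkylation of the nitrile-stabilised benzylic carbanion by the primary chloride (Finkelstein-assisted) should proceed with the tertiary formamide inert and the excess of 3 limiting dialkylation; the new centre is racemic, which is all the route needs.

**Step 3**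
Reactants: 4 2-(3,4-dimethoxyphenyl)-4-[formyl(methyl)amino]butanenitrile
Product: 5 2-(3,4-dimethoxyphenyl)-4-[formyl(methyl)amino]butanal (racemic)
Conditions: Raney Ni, NaH2PO2·H2O, pyridine/AcOH/H2O (2:1:1), 45 °C
Reagents that add atoms: water O
Why: hypophosphite/Raney nickel transfer semi-reduction of the nitrile to the aldimine with hydrolysis in situ (Backeberg–Staskun reduction) should spare the tertiary formamide, which hydride reagents such as DIBAL-H would attack.

**Step 4**
Reactants: 6 2-(3-chloropropyl)-1,3-dioxolane; 7 acrolein
Product: 9 6-(1,3-dioxolan-2-yl)hex-1-en-3-ol (racemic), via Grignard reagent 8 (not isolated)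
Conditions: Mg, iodine (cat.), THF, 55 °C; then 7 (1.1 equiv), −78 → 0 °C; aq. NH4Cl
Reagents that add atoms: none
Why: Grignard formation from the primary chloride and 1,2-addition of this hard nucleophile to acrolein should give the vinyl carbinol, the dioxolane being inert to the basic conditions; the carbinol centre is removed in step 5.

**Step 5**
Reactants: 9 6-(1,3-dioxolan-2-yl)hex-1-en-3-ol
Product: 10 6-(1,3-dioxolan-2-yl)hex-1-en-3-one
Conditions: 2-iodoxybenzoic acid (1.5 equiv), EtOAc, 75 °C; filtered and used at once
Reagents that add atoms: none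
Why: oxidation of the secondary allylic alcohol with 2-iodoxybenzoic acid is essentially neutral, so the acetal should survive and the polymerisation-prone vinyl ketone is obtained by simple filtration.

**Step 6**
Reactants: 5 2-(3,4-dimethoxyphenyl)-4-[formyl(methyl)amino]butanal (racemic); 10 6-(1,3-dioxolan-2-yl)hex-1-en-3-one
Product: 12 (R)-4-(3,4-dimethoxyphenyl)-2-[2-(1,3-dioxolan-2-yl)ethyl]-4-{2-[formyl(methyl)amino]ethyl}cyclohex-2-en-1-one, via Michael adduct 11 (not isolated)
Conditions: 1-(trans-2-aminocyclohexyl)-3-[3,5-bis(trifluoromethyl)phenyl]thiourea (20 mol%, enantiomer chosen to give (S)-11), PhCO2H (20 mol%), toluene, rt; then pyrrolidine (30 mol%), AcOH (30 mol%), 45 °C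
Reagents that add atoms: none
Why: The primary amine of the catalyst condenses with racemic 5 to an aryl-conjugated enamine in which the labile α-centre is erased, and the thiourea hydrogen-bonds the carbonyl of 10 so that conjugate addition should occur on one enamine face, funnelling both enantiomers of 5 into (S)-11 (stereoconvergent amine-catalysed Michael addition of an α-branched aldehyde to a vinyl ketone, the first half of an asymmetric Robinson annulation). Pyrrolidinium acetate then converts the ketone of 11 into an enamine whose α′-carbon attacks the aldehyde (or its iminium ion) in a 6-(enolendo)-exo-trig aldol closure, and loss of water gives enone 12; this is the bond that becomes C4a–C5 of the tetrahydroquinoline. The only stereocentre, quaternary C6, is set by the catalyst in the Michael event and cannot epimerise afterwards because it carries no hydrogen. The step needs facial selectivity (catalyst), C- over N-alkylation of the enamine (soft acceptor) and a regioselective aldol closure. The last is secured because the aldehyde has no α-hydrogen and the other ketone α-carbon could only close a four-membered ring. The acetal and the tertiary formamide should be inert to these weakly acidic amine conditions.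

**Step 7**
Reactants: 12 (R)-4-(3,4-dimethoxyphenyl)-2-[2-(1,3-dioxolan-2-yl)ethyl]-4-{2-[formyl(methyl)amino]ethyl}cyclohex-2-en-1-one
Product: 15 (S)-N-{2-[6-(3,4-dimethoxyphenyl)-5,6,7,8-tetrahydroquinolin-6-yl]ethyl}-N-methylformamide, via keto-aldehyde 13 (not isolated), via alkylidene-dihydropyridine 14 (not isolated)
Conditions: NH4OAc (10 equiv), AcOH/H2O (5:1), 100 °C
Reagents that add atoms: ammonium acetate CC(=O)[O-].[NH4+]
Why: acetal hydrolysis unmasks the aldehyde, ammonia condenses with the unsaturated 1,5-dicarbonyl unit (pyridine synthesis from an ene-1,5-dicarbonyl compound), and the exocyclic C4a=C5 tautomer should aromatise by a proton shift from C4 to C5 without any oxidant; C6 is untouched, and its descriptor changes from R to S only because the CIP priorities change.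

**Compound list**
1 | 2-chloro-N-methylethanamine hydrochloride | CNCCCl.Cl | starting material
2 | N-(2-chloroethyl)-N-methylformamide | O=CN(C)CCCl | intermediate
3 | (3,4-dimethoxyphenyl)acetonitrile | COc1ccc(CC#N)cc1OC | starting material
4 | 2-(3,4-dimethoxyphenyl)-4-[formyl(methyl)amino]butanenitrile (racemic) | COc1ccc(C(C#N)CCN(C)C=O)cc1OC | intermediate
5 | 2-(3,4-dimethoxyphenyl)-4-[formyl(methyl)amino]butanal (racemic) | COc1ccc(C(C=O)CCN(C)C=O)cc1OC | intermediate
6 | 2-(3-chloropropyl)-1,3-dioxolane | ClCCCC1OCCO1 | starting material
7 | acrolein | C=CC=O | starting material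
8 | [3-(1,3-dioxolan-2-yl)propyl]magnesium chloride | Cl[Mg]CCCC1OCCO1 | intermediate
9 | 6-(1,3-dioxolan-2-yl)hex-1-en-3-ol (racemic) | C=CC(O)CCCC1OCCO1 | intermediate
10 | 6-(1,3-dioxolan-2-yl)hex-1-en-3-one | C=CC(=O)CCCC1OCCO1 | intermediate
11 | (S)-2-(3,4-dimethoxyphenyl)-8-(1,3-dioxolan-2-yl)-2-{2-[formyl(methyl)amino]ethyl}-5-oxooctanal | COc1ccc([C@@](C=O)(CCN(C)C=O)CCC(=O)CCCC2OCCO2)cc1OC | intermediate
12 | (R)-4-(3,4-dimethoxyphenyl)-2-[2-(1,3-dioxolan-2-yl)ethyl]-4-{2-[formyl(methyl)amino]ethyl}cyclohex-2-en-1-one | COc1ccc([C@@]2(CCN(C)C=O)CCC(=O)C(CCC3OCCO3)=C2)cc1OC | intermediate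
13 | (R)-4-(3,4-dimethoxyphenyl)-4-{2-[formyl(methyl)amino]ethyl}-2-(3-oxopropyl)cyclohex-2-en-1-one | COc1ccc([C@@]2(CCN(C)C=O)CCC(=O)C(CCC=O)=C2)cc1OC | intermediate
14 | (R)-N-{2-[6-(3,4-dimethoxyphenyl)-4,6,7,8-tetrahydroquinolin-6-yl]ethyl}-N-methylformamide (exocyclic C4a=C5 tautomer) | COc1ccc([C@@]2(CCN(C)C=O)CCC3=NC=CCC3=C2)cc1OC | intermediate
15 | (S)-N-{2-[6-(3,4-dimethoxyphenyl)-5,6,7,8-tetrahydroquinolin-6-yl]ethyl}-N-methylformamide | COc1ccc([C@@]2(CCN(C)C=O)CCc3ncccc3C2)cc1OC | target

**Step count.** Total: 7 steps. Longest linear sequence: 5 steps (1, 2, 3, 6, 7).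

**Steps most likely to fail**

Step 6. The conjugate addition may show poor facial selectivity, because the formamide can compete for the thiourea. Enamine formation from the hindered α-aryl aldehyde may also be slow, leaving the vinyl ketone to oligomerise. The fallback replaces catalysis by auxiliary control and sets out from 5. Condensation of 5 with the appropriate enantiomer of 2-(methoxymethyl)pyrrolidine (toluene, molecular sieves) should give the preformed chiral enamine N-[(E)-3-(3,4-dimethoxyphenyl)-4-[2-(methoxymethyl)pyrrolidin-1-yl]but-3-enyl]-N-methylformamide F1. Addition of F1 to 10 (MeCN, 0 °C → rt), followed by hydrolysis and cyclisation with aqueous AcOH/NaOAc at 60 °C, passes through 11 and comes back to the route at 12. The auxiliary is recovered.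

Step 7. The condensation may stall at non-aromatic dihydropyridine tautomers (incomplete proton shift), or reversible conjugate addition of ammonia to the enone may divert material. The fallback sets out from 12. Hydrogenation of the enone (H2, Pd/C, EtOAc) should give the saturated ketone (4S)-4-(3,4-dimethoxyphenyl)-2-[2-(1,3-dioxolan-2-yl)ethyl]-4-{2-[formyl(methyl)amino]ethyl}cyclohexan-1-one F2 as C2 epimers. The C2 side chain keeps the ring unsymmetrical, so the quaternary centre stays stereogenic. Treatment of F2 with NH2OH·HCl in AcOH at 100 °C (acetal cleavage, oxime formation, cyclisation and loss of water; the classical hydroxylamine pyridine synthesis from a 1,5-dicarbonyl compound) comes back to the route at 15.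

Step 3. The aldimine may be over-reduced to the primary amine, or reduction of the secondary aliphatic nitrile may stall. The fallback sets out from 2. Alkylation of commercial methyl (3,4-dimethoxyphenyl)acetate with 2 (LiHMDS, THF, −78 °C → rt, NaI cat.) should give methyl 2-(3,4-dimethoxyphenyl)-4-[formyl(methyl)amino]butanoate F3. LiBH4 (THF, 0 °C → rt) should reduce the ester but not the tertiary formamide, giving N-[3-(3,4-dimethoxyphenyl)-4-hydroxybutyl]-N-methylformamide F4. Dess–Martin oxidation (NaHCO3, CH2Cl2) then comes back to the route at 5.

**Further compounds**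
F1 | step 6 | N-[(E)-3-(3,4-dimethoxyphenyl)-4-[2-(methoxymethyl)pyrrolidin-1-yl]but-3-enyl]-N-methylformamide (one enantiomer; auxiliary drawn without its configuration) | COCC1CCCN1/C=C(/c1ccc(OC)c(OC)c1)CCN(C)C=O
F2 | step 7 | (4S)-4-(3,4-dimethoxyphenyl)-2-[2-(1,3-dioxolan-2-yl)ethyl]-4-{2-[formyl(methyl)amino]ethyl}cyclohexan-1-one (C2 epimers) | COc1ccc([C@@]2(CCN(C)C=O)CCC(=O)C(CCC3OCCO3)C2)cc1OC
F3 | step 3 | methyl 2-(3,4-dimethoxyphenyl)-4-[formyl(methyl)amino]butanoate (racemic) | COC(=O)C(CCN(C)C=O)c1ccc(OC)c(OC)c1
F4 | step 3 | N-[3-(3,4-dimethoxyphenyl)-4-hydroxybutyl]-N-methylformamide (racemic) | OCC(CCN(C)C=O)c1ccc(OC)c(OC)c1
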